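**Assumption:** the target has no stereocentre and no stereogenic double bond, so it is achiral and "single enantiomer" is met by the compound itself. The one stereocentre that appears on the way (in 5 and 6) is racemic and is destroyed by decarboxylation in step 3.

**Retrosynthetic overview**
- Target 11 ⇒ ester C–O disconnection to pentacosanoic acid 9 and 2-phenylethanol 10.
- 9 ⇒ 4-oxopentacosanoic acid 7 (C=O to CH2, Wolff–Kishner).
- 7 ⇒ 2-docosanoylsuccinate 5 (loss of both tert-butyl groups and one CO2).
- 5 ⇒ key C3–C4 bond by crossed Claisen condensation of the lithium enolate of di-tert-butyl succinate 3 (C3 piece) with docosanoyl chloride 2 (C22 piece, from behenic acid 1).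
- No ring is formed; the only ring (phenyl) is bought with 10.

**Route**

Step 1
Reactants: 1 docosanoic acid (behenic acid)
Product: 2 docosanoyl chloride
Conditions: SOCl2 (2 equiv), DMF (cat.), toluene, 70 °C, 2 h; evaporate, strip with toluene
Reagents that add atoms: thionyl chloride, ClS(Cl)=O
Why: Nucleophilic acyl substitution (acid to acid chloride, Vilsmeier-catalysed) is driven to completion by loss of gaseous SO2 and HCl, and the saturated chain has nothing else that can react.

Step 2
Reactants: 2 docosanoyl chloride; 3 di-tert-butyl succinate
Product: 5 di-tert-butyl 2-docosanoylbutanedioate (racemic), via succinate lithium enolate 4 (not isolated)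
Conditions: 3 (2.2 equiv), LDA (2.2 equiv, commercial solution), THF, −78 °C, 45 min; then 2 (1.0 equiv) in THF, −78 → 0 °C; aq. NH4Cl
Reagents that add atoms: none
Why: Crossed Claisen condensation: the preformed lithium enolate of the bulky tert-butyl ester does not self-condense at −78 °C and is C-acylated by the acid chloride, while the second equivalent of enolate takes up the acidic proton of the β-keto ester formed; the new stereocentre is racemic and is removed in step 3.

Step 3
Reactants: 5 di-tert-butyl 2-docosanoylbutanedioate
Product: 7 4-oxopentacosanoic acid, via 2-docosanoylbutanedioic acid 6 (not isolated)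
Conditions: TFA/CH2Cl2 1:1, rt, 4 h; evaporate; toluene, 110 °C, 2 h
Reagents that add atoms: none
Why: Acidolysis of both tert-butyl esters (loss of isobutene) followed by thermal decarboxylation of the β-keto acid through its cyclic six-membered transition state removes only the carboxyl β to the ketone, leaving the γ-keto acid.

Step 4
Reactants: 7 4-oxopentacosanoic acid
Product: 9 pentacosanoic acid, via 4-hydrazinylidenepentacosanoic acid 8 (not isolated)
Conditions: N2H4·H2O (5 equiv), KOH (4 equiv), diethylene glycol, 130 °C, 2 h; distil to 200 °C, 4 h; aq. HCl
Reagents that add atoms: none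
Why: Wolff–Kishner reduction (Huang-Minlon modification): the hydrazone, kept open as its carboxylate by hot KOH (which also reopens any cyclic dihydropyridazinone), loses N2 to give the methylene, and a saturated fatty acid salt tolerates these conditions.

Step 5
Reactants: 9 pentacosanoic acid; 10 2-phenylethanol
Product: 11 2-phenylethyl pentacosanoate
Conditions: 10 (3 equiv), TsOH·H2O (5 mol %), toluene, reflux, Dean–Stark, 12 h; aq. NaHCO3; recrystallise from acetone
Reagents that add atoms: none
Why: Fischer esterification of an unhindered acid with a primary alcohol is driven to completion by azeotropic removal of water, and no stereocentre is involved.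

**Compound list**
1 | docosanoic acid (behenic acid) | CCCCCCCCCCCCCCCCCCCCCC(=O)O | starting material
2 | docosanoyl chloride | CCCCCCCCCCCCCCCCCCCCCC(=O)Cl | intermediate
3 | di-tert-butyl succinate (di-tert-butyl butanedioate) | CC(C)(C)OC(=O)CCC(=O)OC(C)(C)C | starting material
4 | lithium enolate of di-tert-butyl succinate | [Li+].CC(C)(C)OC(=O)CC=C([O-])OC(C)(C)C | intermediate
5 | di-tert-butyl 2-docosanoylbutanedioate (racemic) | CCCCCCCCCCCCCCCCCCCCCC(=O)C(CC(=O)OC(C)(C)C)C(=O)OC(C)(C)C | intermediate
6 | 2-docosanoylbutanedioic acid (racemic) | CCCCCCCCCCCCCCCCCCCCCC(=O)C(CC(=O)O)C(=O)O | intermediate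
7 | 4-oxopentacosanoic acid | CCCCCCCCCCCCCCCCCCCCCC(=O)CCC(=O)O | intermediate
8 | 4-hydrazinylidenepentacosanoic acid (hydrazone of 7, present as its potassium salt) | CCCCCCCCCCCCCCCCCCCCCC(=NN)CCC(=O)O | intermediate
9 | pentacosanoic acid | CCCCCCCCCCCCCCCCCCCCCCCCC(=O)O | intermediate
10 | 2-phenylethanol | OCCc1ccccc1 | starting material
11 | 2-phenylethyl pentacosanoate | CCCCCCCCCCCCCCCCCCCCCCCCC(=O)OCCc1ccccc1 | target

**Total step count:** 5
**Longest linear sequence:** 5 steps (1 → 2 → 5 → 7 → 9 → 11)

**Three steps most likely to fail, with fallbacks**

Step 2 (crossed Claisen). The C22 acid chloride is poorly soluble at −78 °C, and O-acylation or double acylation of the kinetic enolate can lower the yield. The fallback sets out from 2 and comes back to the route at 7. Docosanoyl chloride 2 is used to C-acylate the sodium enolate of commercial triethyl ethane-1,1,2-tricarboxylate (CCOC(=O)CC(C(=O)OCC)C(=O)OCC; NaH, THF/toluene, 0 → 60 °C). This doubly stabilised malonate enolate needs no cryogenic conditions, and its product has no acidic α-hydrogen. It gives triethyl 3-oxotetracosane-1,2,2-tricarboxylate F1. Heating F1 in AcOH/H2SO4/H2O at reflux hydrolyses the three esters and decarboxylates twice (ketonic cleavage of an acylmalonate) to give 7.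

Step 4 (Wolff–Kishner on a γ-keto acid). Hydrazine can trap the substrate as a cyclic dihydropyridazinone, and the long-chain soap foams badly at 200 °C. The fallback sets out from 7 and comes back to the route at 11, putting the ester on first and removing the ketone under neutral conditions. Acid 7 is coupled with 10 (EDC·HCl, DMAP, CH2Cl2, rt) to give 2-phenylethyl 4-oxopentacosanoate F2. The ketone is converted with ethane-1,2-dithiol and BF3·OEt2 (CH2Cl2, rt) into 2-phenylethyl 3-(2-henicosyl-1,3-dithiolan-2-yl)propanoate F3. Raney nickel (W-2, washed neutral; THF, reflux) then desulfurises F3 to 11 (Mozingo reduction). The ester and the phenyl ring survive because the ester C–O bond is not benzylic.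

Step 5 (Fischer esterification). The waxy acid may not reach full conversion, and the excess alcohol has to be separated from a waxy ester. The fallback sets out from 9 and comes back to the route at 11, making the ester by O-alkylation of the carboxylate instead of acyl substitution. Acid 9 is neutralised with Cs2CO3 in DMF to give caesium pentacosanoate F4, which is alkylated with (2-bromoethyl)benzene (BrCCc1ccccc1; DMF, 60 °C, SN2) to give 11. The weakly basic carboxylate keeps elimination to styrene minor.

**Further compounds**
F1 | step 2 | triethyl 3-oxotetracosane-1,2,2-tricarboxylate | CCCCCCCCCCCCCCCCCCCCCC(=O)C(CC(=O)OCC)(C(=O)OCC)C(=O)OCC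
F2 | step 4 | 2-phenylethyl 4-oxopentacosanoate | CCCCCCCCCCCCCCCCCCCCCC(=O)CCC(=O)OCCc1ccccc1
F3 | step 4 | 2-phenylethyl 3-(2-henicosyl-1,3-dithiolan-2-yl)propanoate | CCCCCCCCCCCCCCCCCCCCCC1(CCC(=O)OCCc2ccccc2)SCCS1
F4 | step 5 | caesium pentacosanoate | [Cs+].[O-]C(=O)CCCCCCCCCCCCCCCCCCCCCCCC
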